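The route rests on disconnecting the diaryl ether bond of the seven-membered dioxepinone ring between the ring A oxygen ortho to the ester carbonyl and the ring B carbon para to the free ring B phenol, the only C–H carbon of that ring. A phenol-coupling cytochrome P450 closes this O–C bond and the central ring in one operation from a depside, the ester of a ring A salicylic acid with 5,7-dihydroxy-6-methylphthalide. The ring A hydroxyl meta to the ester is carried as a benzyl ether so that each ring offers a single oxidisable phenol. Hydrogenolysis and a late enzymatic hydroxylation of the phthalide CH2 then give the (R)-lactol.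

Key step: step 9

Remark on the chemistry: the only stereocentre is a hemiacetal carbon that can equilibrate through the ring-opened formyl acid; it is assumed that the closed (R)-lactol keeps its configuration when it is formed last, held at pH 6 or below, kept cold and never exposed to base.

Step 1
Reactants: 1 3,4,5-trimethoxytoluene
Product: 3 2,3,4-trimethoxy-6-methylbenzaldehyde, via aryl iminium chloride 2 (not isolated)
Conditions: POCl3, DMF, 0 → 80 °C; then aq. NaOAc
Reagents that add atoms: N,N-dimethylformamide CN(C)C=O; water O
Why: Vilsmeier–Haack formylation of this electron-rich arene can only take place at one of the two equivalent free ring positions, and hydrolysis of the iminium salt releases the aldehyde.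

Step 2
Reactants: 3 2,3,4-trimethoxy-6-methylbenzaldehyde
Product: 5 2,3-dihydroxy-4-methoxy-6-methylbenzaldehyde, via cyclic chloroborate 4 (not isolated)
Conditions: BCl3 (3 equiv), CH2Cl2, 0 °C → rt; then H2O
Reagents that add atoms: none
Why: Chelation-directed Lewis acid ether cleavage, in which BCl3 held by the formyl oxygen cleaves the ortho methoxy group and the resulting aryloxyboron chloride cleaves the neighbouring methoxy group by closing a five-membered borate, while the 4-methoxy group lies out of reach of boron and should remain.

Step 3
Reactants: 5 2,3-dihydroxy-4-methoxy-6-methylbenzaldehyde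
Product: 7 3-(benzyloxy)-2-hydroxy-4-methoxy-6-methylbenzaldehyde, via disodium dianion 6 (not isolated)
Conditions: NaH (2.1 equiv), DMF, 0 °C; BnBr (1.0 equiv), 0 °C → rt; aq. HCl
Reagents that add atoms: benzyl bromide BrCc1ccccc1
Why: Regioselective Williamson etherification through the dianion, whose 3-oxide is neither conjugated with nor chelated to the formyl group and is therefore the more nucleophilic oxygen toward one equivalent of benzyl bromide.

Step 4
Reactants: 7 3-(benzyloxy)-2-hydroxy-4-methoxy-6-methylbenzaldehyde
Product: 8 3-(benzyloxy)-2-hydroxy-4-methoxy-6-methylbenzoic acid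
Conditions: NaClO2, NaH2PO4, sulfamic acid, dioxane/H2O, 0 °C → rt
Reagents that add atoms: sodium chlorite [Na+].[O-]Cl=O
Why: Lindgren (Pinnick-type) chlorite oxidation converts the aldehyde to the acid under mildly acidic conditions that spare the benzyl ether, with sulfamic acid trapping hypochlorite before it can chlorinate the electron-rich ring.

Step 5
Reactants: 9 3,5-dimethoxy-4-methylbenzoic acid
Product: 10 (3,5-dimethoxy-4-methylphenyl)methanol
Conditions: LiAlH4, THF, 0 °C → reflux; NaOH/H2O work-up
Reagents that add atoms: none
Why: Hydride reduction of a carboxylic acid to the benzylic alcohol is standard and nothing else in 9 is reducible.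

Step 6
Reactants: 10 (3,5-dimethoxy-4-methylphenyl)methanol
Product: 13 5,7-dimethoxy-6-methylisobenzofuran-1(3H)-one, via dilithio species 11 (not isolated), via hydroxy acid 12 (not isolated)
Conditions: n-BuLi (2.3 equiv), TMEDA, toluene, 0 °C → rt; CO2 (s), −78 °C → rt; 2 M HCl, rt
Reagents that add atoms: carbon dioxide O=C=O
Why: Directed ortho-metalation, in which the lithium alkoxide and the neighbouring methoxy group together direct lithiation to the ring carbon between them (the two such carbons are equivalent by symmetry and the carbon between the methoxy groups carries the methyl), followed by carboxylation and lactonisation of the ortho-hydroxymethyl acid on acidification.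

Step 7
Reactants: 13 5,7-dimethoxy-6-methylisobenzofuran-1(3H)-one
Product: 15 5,7-dihydroxy-6-methylisobenzofuran-1(3H)-one, via bis(dibromoboryl) ether 14 (not isolated)
Conditions: BBr3 (3 equiv), CH2Cl2, −78 °C → rt; then H2O, aq. NaHCO3
Reagents that add atoms: none
Why: Lewis acid cleavage of both aryl methyl ethers with BBr3 is standard for methoxyphthalides, and any lactone opened to the bromomethyl acid should reclose during the aqueous work-up.

Step 8
Reactants: 8 3-(benzyloxy)-2-hydroxy-4-methoxy-6-methylbenzoic acid; 15 5,7-dihydroxy-6-methylisobenzofuran-1(3H)-one
Product: 17 O-benzyl depside (7-hydroxy-6-methyl-1-oxo-1,3-dihydroisobenzofuran-5-yl 3-(benzyloxy)-2-hydroxy-4-methoxy-6-methylbenzoate), via mixed trifluoroacetic anhydride 16 (not isolated)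
Conditions: TFAA (2.5 equiv), toluene/THF, 0 °C → rt; aq. NaHCO3
Reagents that add atoms: none
Why: Depside esterification through the mixed trifluoroacetic anhydride, in which the chelated 2-hydroxyl of the acid and the 7-hydroxyl of the phthalide (hydrogen-bonded to the lactone carbonyl) are poor nucleophiles, so acylation should occur at the free 5-hydroxyl of 15.

Step 9
Reactants: 17 O-benzyl depside
Product: 18 O-benzyl depsidone phthalide (benzoate 2-oxygen bonded to phthalide C-4; ring A 3-OBn/4-OMe/6-CH3; ring B 7-OH/6-CH3; lactone CH2 intact)
Conditions: depsidone-forming cytochrome P450 (DepG type) with its NADPH-dependent reductase, expressed in Aspergillus oryzae, resting cells, glucose, air, phosphate buffer pH 6.5, 2% DMSO, 28 °C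
Reagents that add atoms: none
Why: The high-valent oxoiron haem (tetravalent iron) of the enzyme removes a hydrogen atom from the ring A phenol ortho to the ester carbonyl and from the chelated ring B phenol; the ring B phenoxyl radical has spin density at phthalide C-4, para to its oxygen, and this carbon recombines with the ring A phenoxyl oxygen, after which tautomerisation of the cyclohexadienone restores the arene. The closest known reaction type is the cytochrome P450 depside-to-depsidone phenol coupling of fungal and lichen depsidone biosynthesis, applied here to a non-native depside. The seven-membered ring closes by intramolecular O–C radical recombination at an sp2 carbon whose ester-bearing neighbour lies inside the new ring (formally 7-endo-trig). No stereocentre is formed. The step needs O–C coupling at a single site and no quinone formation: C-4 is the only C–H carbon of ring B, only the ring A oxygen ortho to the ester can reach it through a seven-membered ring, and the benzyl ether removes the ring A catechol that could otherwise be oxidised to an ortho-quinone. Because the two partners are already joined through the ester, the crowded diaryl ether is made intramolecularly and no halide has to be installed beforehand.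

Step 10
Reactants: 18 O-benzyl depsidone phthalide
Product: 19 depsidone phthalide (18 with the benzyl ether replaced by OH; the target lacking only the lactol hydroxyl)
Conditions: H2 (1 atm), 10% Pd/C, EtOAc, rt
Reagents that add atoms: none
Why: Hydrogenolysis of the aryl benzyl ether is standard and should leave the aryl ester, the diaryl ether and the phthalide lactone (a cyclic benzylic ester that is cleaved only slowly) untouched when stopped after one equivalent of hydrogen.

Step 11
Reactants: 19 depsidone phthalide
Product: 20 (R)-lactol depsidone (target; 19 with OH on the former phthalide CH2 carbon, R configuration)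
Conditions: recombinant Agrocybe aegerita unspecific peroxygenase (variant picked from a panel for the R lactol), H2O2 (1.1 equiv, syringe pump), ascorbic acid, potassium phosphate buffer pH 6.0, 10% MeCN, 20 °C; cold EtOAc extraction
Reagents that add atoms: hydrogen peroxide OO
Why: Proposed new method: the peroxygenase oxoiron porphyrin radical cation should abstract the pro-S hydrogen of the phthalide CH2 (benzylic and alpha to the lactone oxygen) and return hydroxyl to the same face by oxygen rebound, so the haem pocket of the chosen variant sets the (R) hemiacetal centre with retention; the closest known reaction types are peroxygenase hydroxylation of benzylic C–H bonds of alkylbenzenes to enantioenriched alcohols and alpha-hydroxylation of ethers to hemiacetals, while ascorbate should return any phenoxyl radical to the phenol and slow peroxide dosing should limit over-oxidation.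

Compound list
1 | 3,4,5-trimethoxytoluene | COc1cc(C)cc(OC)c1OC | starting material
2 | N,N-dimethyl(2,3,4-trimethoxy-6-methylbenzylidene)iminium chloride (not isolated) | C[N+](C)=Cc1c(C)cc(OC)c(OC)c1OC.[Cl-] | intermediate
3 | 2,3,4-trimethoxy-6-methylbenzaldehyde | COc1cc(C)c(C=O)c(OC)c1OC | intermediate
4 | 2-chloro-7-methoxy-5-methyl-1,3,2-benzodioxaborole-4-carbaldehyde (not isolated) | COc1cc(C)c(C=O)c2OB(Cl)Oc12 | intermediate
5 | 2,3-dihydroxy-4-methoxy-6-methylbenzaldehyde | COc1cc(C)c(C=O)c(O)c1O | intermediate
6 | disodium 3-formyl-6-methoxy-4-methylbenzene-1,2-diolate (not isolated) | COc1cc(C)c(C=O)c([O-])c1[O-].[Na+].[Na+] | intermediate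
7 | 3-(benzyloxy)-2-hydroxy-4-methoxy-6-methylbenzaldehyde | COc1cc(C)c(C=O)c(O)c1OCc1ccccc1 | intermediate
8 | 3-(benzyloxy)-2-hydroxy-4-methoxy-6-methylbenzoic acid | COc1cc(C)c(C(=O)O)c(O)c1OCc1ccccc1 | intermediate
9 | 3,5-dimethoxy-4-methylbenzoic acid | COc1cc(C(=O)O)cc(OC)c1C | starting material
10 | (3,5-dimethoxy-4-methylphenyl)methanol | COc1cc(CO)cc(OC)c1C | intermediate
11 | lithium (2-lithio-3,5-dimethoxy-4-methylphenyl)methanolate (not isolated) | [Li]OCc1cc(OC)c(C)c(OC)c1[Li] | intermediate
12 | 6-(hydroxymethyl)-2,4-dimethoxy-3-methylbenzoic acid (not isolated) | COc1cc(CO)c(C(=O)O)c(OC)c1C | intermediate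
13 | 5,7-dimethoxy-6-methylisobenzofuran-1(3H)-one | COc1cc2COC(=O)c2c(OC)c1C | intermediate
14 | 5,7-bis(dibromoboryloxy)-6-methylisobenzofuran-1(3H)-one (not isolated) | Cc1c(OB(Br)Br)cc2COC(=O)c2c1OB(Br)Br | intermediate
15 | 5,7-dihydroxy-6-methylisobenzofuran-1(3H)-one | Cc1c(O)cc2COC(=O)c2c1O | intermediate
16 | 3-(benzyloxy)-2-hydroxy-4-methoxy-6-methylbenzoic trifluoroacetic anhydride (not isolated) | COc1cc(C)c(C(=O)OC(=O)C(F)(F)F)c(O)c1OCc1ccccc1 | intermediate
17 | O-benzyl depside: 7-hydroxy-6-methyl-1-oxo-1,3-dihydroisobenzofuran-5-yl 3-(benzyloxy)-2-hydroxy-4-methoxy-6-methylbenzoate | COc1cc(C)c(C(=O)Oc2cc3COC(=O)c3c(O)c2C)c(O)c1OCc1ccccc1 | intermediate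
18 | O-benzyl depsidone phthalide: dibenzo[b,e][1,4]dioxepin-11-one in which ring A carries, going round from the carbonyl-bearing carbon, the ether oxygen, OBn, OMe, H and CH3, and ring B carries the ester oxygen, CH3, OH, the lactone C=O carbon and the lactone CH2 carbon next to the ether-bearing carbon | COc1cc(C)c2c(c1OCc4ccccc4)Oc1c(c(C)c(O)c3c1COC3=O)OC2=O | intermediate
19 | depsidone phthalide: 18 with OH in place of OBn | COc1cc(C)c2c(c1O)Oc1c(c(C)c(O)c3c1COC3=O)OC2=O | intermediate
20 | (R)-lactol depsidone: 19 with OH on the lactone carbon attached to ring B next to the ether-bearing carbon, R configuration | COc1cc(C)c2c(c1O)Oc1c(c(C)c(O)c3c1[C@H](O)OC3=O)OC2=O | target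

Total step count: 11. Longest linear sequence: 8 steps (1 → 3 → 5 → 7 → 8 → 17 → 18 → 19 → 20; the ring B branch 9 → 10 → 13 → 15 joins at step 8).

Steps most likely to fail

Step 11. Hydrogen abstraction may occur at the two aryl methyl groups instead of the phthalide CH2, the peroxidase side activity may oxidise the phenols by one electron, the enzyme may show poor enantiotopic selection, and the labile lactol may racemise on isolation. The fallback uses known chemistry and sets out from 19. Acetylation of both phenols (Ac2O, pyridine) should give the diacetate F1. Wohl–Ziegler bromination (NBS, AIBN, PhCF3, reflux) at the lactone CH2 should give the racemic 3-bromophthalide diacetate F2. Hydrolysis of the bromide and of both aryl acetates in one pot (2 M HCl, aqueous dioxane, 70 °C) should give the racemic lactol F3. Preparative chiral HPLC on an immobilised amylose phase with acidified eluent at low temperature then separates F3 into the target and the (S)-lactol F4, which can be re-equilibrated to F3 and recycled. The fallback comes back to the route at 20.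

Step 9. The non-native depside with its benzyl ether may not bind productively in the enzyme pocket (no turnover), the benzyl group may be removed oxidatively and the freed catechol oxidised further, or intermolecular coupling may compete. The fallback replaces oxidative coupling by a copper-mediated cross-coupling with a halide installed beforehand; it sets out from 15 and uses 8. Bromination of 15 at its only free ring position (NBS, MeCN, 0 °C) should give 4-bromo-5,7-dihydroxy-6-methylisobenzofuran-1(3H)-one F5. Esterification with 8 under the conditions of step 8 should give the bromo depside F6. Intramolecular Ullmann ether synthesis (copper iodide CuI with monovalent copper, N,N-dimethylglycine, Cs2CO3, dioxane, 90 °C) should then join the benzoate 2-oxygen to the brominated carbon. The fallback comes back to the route at 18.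

Step 3. Regiocontrol may be lost through alkylation at the chelated 2-oxygen, or both oxygens may be benzylated. The fallback sets out from 5: exhaustive benzylation (BnBr, K2CO3, DMF, 60 °C) should give 2,3-bis(benzyloxy)-4-methoxy-6-methylbenzaldehyde F7. Chelation-controlled cleavage of only the benzyl ether ortho to the formyl group (MgBr2·OEt2, toluene/Et2O, 80 °C) then comes back to the route at 7.

Further compounds
F1 | step 11 | di-O-acetate of 19 (both phenols acetylated) | COc1cc(C)c2c(c1OC(C)=O)Oc1c(c(C)c(OC(C)=O)c3c1COC3=O)OC2=O
F2 | step 11 | racemic 3-bromophthalide diacetate (F1 with Br on the lactone CH carbon) | COc1cc(C)c2c(c1OC(C)=O)Oc1c(c(C)c(OC(C)=O)c3c1C(Br)OC3=O)OC2=O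
F3 | step 11 | racemic lactol depsidone | COc1cc(C)c2c(c1O)Oc1c(c(C)c(O)c3c1C(O)OC3=O)OC2=O
F4 | step 11 | (S)-lactol depsidone | COc1cc(C)c2c(c1O)Oc1c(c(C)c(O)c3c1[C@@H](O)OC3=O)OC2=O
F5 | step 9 | 4-bromo-5,7-dihydroxy-6-methylisobenzofuran-1(3H)-one | Cc1c(O)c(Br)c2COC(=O)c2c1O
F6 | step 9 | bromo depside: 4-bromo-7-hydroxy-6-methyl-1-oxo-1,3-dihydroisobenzofuran-5-yl 3-(benzyloxy)-2-hydroxy-4-methoxy-6-methylbenzoate | COc1cc(C)c(C(=O)Oc2c(Br)c3COC(=O)c3c(O)c2C)c(O)c1OCc1ccccc1
F7 | step 3 | 2,3-bis(benzyloxy)-4-methoxy-6-methylbenzaldehyde | COc1cc(C)c(C=O)c(OCc2ccccc2)c1OCc1ccccc1
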